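**Plan**
Cuts (acid numbering: C1 = CO2H, O–O bridge from C3 to C6, C17 = benzylic CH2): C9=C10 (Wittig, then diimide), C2–C3 (ketene acetal on a C3 peroxycarbenium ion), O–C3 (ring closure), C6–OO (radical peroxidation of a C6 methylene), and C4–C5 plus C7–C8 (double enolate alkylation).
Enabling feature: C6 of the 1,2-dioxane carries two arms, C5–C4(CH3) and C7–C8(CH3), of the same constitution and the same sense of chirality. With C3 and C9 both as CHO, C6 is therefore not a stereocentre, and the tertiary C–OO bond can be made by a stereorandom radical reaction without giving isomers.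
Forward order: the C3–C9 chain is built in two directions (steps 1–4). The only ring closes on one of the two formyl groups (step 5). The free arm then takes the phenylalkyl chain (steps 6, 7, 9), C3 takes the acetate unit (step 8), and the ester is hydrolysed (step 10).
Stereochemistry: C4 and C8 come from one Evans auxiliary used twice. C6 arises in the reversible ring closure by choice between the two diastereotopic arms. C3 comes from stereoconvergent axial attack on the peroxycarbenium half-chair.

Key step: step 5

Remark: the acid numbering above is used for all intermediates, and (8-bromooctyl)benzene is taken as a commercial compound.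

**Step 1**
Reactants: 1 (R)-4-benzyl-3-propionyloxazolidin-2-one (slightly more than 2 equiv); 2 3-bromo-2-(bromomethyl)prop-1-ene
Product: 5 (4R,4'R)-3,3'-[(2S,6S)-2,6-dimethyl-4-methyleneheptanedioyl]bis(4-benzyloxazolidin-2-one), via sodium enolate 3 (not isolated), via monoalkylated bromide 4 (not isolated)
Conditions: NaN(SiMe3)2, THF, −78 °C; then 2, −78 to −30 °C
Reagents that add atoms: none
Why: Evans asymmetric alkylation run in both directions, in which the chelated sodium (Z)-enolate attacks the reactive allylic bromide on the face opposite the benzyl group, so that C4 and C8 are set with the same sense (S,S in 5) and any mismatched event ends in a separable diastereomer.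

**Step 2**
Reactants: 5 bis-imide
Product: 6 (2S,6S)-2,6-dimethyl-4-methyleneheptane-1,7-diol
Conditions: LiBH4, H2O (2 equiv), Et2O, 0 °C
Reagents that add atoms: none
Why: Reductive removal of the Evans auxiliary, in which LiBH4 reduces only the exocyclic imide carbonyl groups to primary alcohols and leaves the alkene and the alpha stereocentres untouched.

**Step 3**
Reactants: 6 diol
Product: 7 (2S,6S)-2,4,6-trimethyl-4-(triethylsilylperoxy)heptane-1,7-diol
Conditions: Co(thd)2 [bis(2,2,6,6-tetramethylheptane-3,5-dionato)cobalt, divalent cobalt] (5 mol %), O2 (1 atm), Et3SiH, ClCH2CH2Cl, rt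
Reagents that add atoms: dioxygen O=O; triethylsilane CC[SiH](CC)CC
Why: Mukaiyama–Isayama peroxidation, in which a cobalt hydride gives H to the CH2 end of the 1,1-disubstituted alkene, O2 traps the tertiary C6 radical and the cobalt peroxide is silylated; free hydroxyl groups are tolerated, and no stereocentre arises because both arms on C6 are identical.

**Step 4**
Reactants: 7 silylperoxy diol
Product: 8 (2S,6S)-2,4,6-trimethyl-4-(triethylsilylperoxy)heptanedial
Conditions: Dess–Martin periodinane, pyridine, CH2Cl2, 0 °C to rt
Reagents that add atoms: none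
Why: Dess–Martin oxidation is non-reducing and nearly neutral, so both primary alcohols should give aldehydes without epimerisation at C4 or C8 and without loss of the silyl peroxide.

**Step 5**
Reactants: 8 silylperoxy dialdehyde
Product: 9 (S)-2-methyl-3-[(3R,5S)-3,5-dimethyl-6-(triethylsilyloxy)-1,2-dioxan-3-yl]propanal (acid numbering 4S,6R,8S; both anomers at C3)
Conditions: Et3SiOSO2CF3 (5 mol %), 2,6-di-tert-butyl-4-methylpyridine (10 mol %), CH2Cl2 (high dilution), −78 to −40 °C; Et3N quench
Reagents that add atoms: none
Why: Proposed new method: the catalyst passes Et3Si+ to a formyl oxygen, the silicon-bearing peroxide oxygen adds to the silyloxycarbenium carbon C3 (6-exo-trig), and loss of Et3Si+ from the peroxonium ion returns the catalyst, so 8 isomerises to 9 with no reagent consumed and every event reversible. The closest known reaction types are the Noyori acetalisation of carbonyl compounds with alkoxysilanes under silyl triflate catalysis and the silyl-triflate-catalysed condensation of silyl peroxides with aldehydes or ketones that leads to 1,2,4-trioxanes, and the spontaneous closure of 4-hydroperoxy aldehydes to 1,2-dioxan-3-ols shows that this ring size is favoured. The single ring (1,2-dioxane) closes through a chair with the C4 methyl group equatorial. C6 becomes a stereocentre only here: closure on one arm puts the C6 methyl axial and the branched C7 arm equatorial (6R, needed), closure on the other arm would force the branched arm axial, so the former should prevail at equilibrium; C3 forms as an anomeric mixture, which does not matter because step 8 passes through a planar cation. The selectivity needed is between two diastereotopic formyl groups, the like-configured C4 and C8 centres secure it through the chair, and material closed the wrong way is not lost because ring opening under the same catalyst erases C6 again. The silyl transfer also locks the lactol oxygen and leaves the second formyl group free, with no chance of kinetic capture of an open-chain hydroperoxide.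

**Step 6**
Reactants: 10 (8-bromooctyl)benzene
Product: 11 (8-phenyloctyl)triphenylphosphonium bromide
Conditions: PPh3, MeCN, reflux
Reagents that add atoms: triphenylphosphine c1ccccc1P(c1ccccc1)c1ccccc1
Why: SN2 quaternisation of triphenylphosphine by an unhindered primary bromide.

**Step 7**
Reactants: 9 aldehyde; 11 phosphonium salt
Product: 13 (3R,5S)-3,5-dimethyl-3-[(2S,3Z)-2-methyl-11-phenylundec-3-en-1-yl]-6-(triethylsilyloxy)-1,2-dioxane, via ylide 12 (not isolated)
Conditions: 11, NaN(SiMe3)2, THF, 0 °C; then 9, −78 °C to 0 °C
Reagents that add atoms: none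
Why: Wittig olefination with a non-stabilised ylide is fast on the free aldehyde at low temperature, so C8 should not epimerise, the dialkyl peroxide and silyl acetal should survive, and the alkene geometry is irrelevant because step 9 removes it.

**Step 8**
Reactants: 13 silyl peroxyacetal; 14 1-(tert-butyldimethylsilyloxy)-1-methoxyethene
Product: 15 methyl 2-[(3S,4S,6R)-4,6-dimethyl-6-[(2S,3Z)-2-methyl-11-phenylundec-3-en-1-yl]-1,2-dioxan-3-yl]acetate
Conditions: 14 (2 equiv), Me3SiOSO2CF3 (0.2 equiv), CH2Cl2, −78 °C
Reagents that add atoms: none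
Why: Lewis-acid-mediated substitution of a cyclic peroxyacetal by a silyl ketene acetal (Mukaiyama-type addition to a peroxycarbenium ion), in which both anomers give the same half-chair cation with the C4 methyl and C7 arm pseudo-equatorial and the C6 methyl pseudo-axial, and the nucleophile adds along the axial trajectory that leads directly to the chair, opposite the axial C6 methyl, which places C2 axial and cis to the C4 methyl (3S).

**Step 9**
Reactants: 15 unsaturated ester
Product: 16 methyl 2-[(3S,4S,6R)-4,6-dimethyl-6-[(2R)-2-methyl-11-phenylundecyl]-1,2-dioxan-3-yl]acetate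
Conditions: KO2CN=NCO2K, AcOH, MeOH/CH2Cl2, 0 °C to rt
Reagents that add atoms: none
Why: Diimide reduction transfers H2 in a concerted way to the unhindered cis-disubstituted alkene and does not cleave the O–O bond, the ester or the arene.

**Step 10**
Reactants: 16 saturated ester
Product: 17 2-[(3S,4S,6R)-4,6-dimethyl-6-[(2R)-2-methyl-11-phenylundecyl]-1,2-dioxan-3-yl]acetic acid (target)
Conditions: LiOH, THF/H2O, 0 °C to rt; then 1 M HCl
Reagents that add atoms: lithium hydroxide [Li+].[OH-]
Why: Saponification by acyl–oxygen cleavage should be faster than deprotonation at C2, and the carboxylate once formed resists retro-oxa-Michael opening, so C3 is kept.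

**Compound list**
1 | (R)-4-benzyl-3-propionyloxazolidin-2-one | CCC(=O)N1[C@H](Cc2ccccc2)COC1=O | starting material
2 | 3-bromo-2-(bromomethyl)prop-1-ene | BrCC(=C)CBr | starting material
3 | sodium (Z)-enolate of 1 | C/C=C(\[O-])N1[C@H](Cc2ccccc2)COC1=O.[Na+] | intermediate
4 | (R)-4-benzyl-3-[(S)-4-(bromomethyl)-2-methylpent-4-enoyl]oxazolidin-2-one | BrCC(=C)C[C@H](C)C(=O)N1[C@H](Cc2ccccc2)COC1=O | intermediate
5 | (4R,4'R)-3,3'-[(2S,6S)-2,6-dimethyl-4-methyleneheptanedioyl]bis(4-benzyloxazolidin-2-one) | O=C1OC[C@@H](Cc2ccccc2)N1C(=O)[C@@H](C)CC(=C)C[C@H](C)C(=O)N1[C@H](Cc2ccccc2)COC1=O | intermediate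
6 | (2S,6S)-2,6-dimethyl-4-methyleneheptane-1,7-diol | OC[C@@H](C)CC(=C)C[C@H](C)CO | intermediate
7 | (2S,6S)-2,4,6-trimethyl-4-(triethylsilylperoxy)heptane-1,7-diol | OC[C@@H](C)CC(C)(OO[Si](CC)(CC)CC)C[C@H](C)CO | intermediate
8 | (2S,6S)-2,4,6-trimethyl-4-(triethylsilylperoxy)heptanedial | O=C[C@@H](C)CC(C)(OO[Si](CC)(CC)CC)C[C@H](C)C=O | intermediate
9 | (S)-2-methyl-3-[(3R,5S)-3,5-dimethyl-6-(triethylsilyloxy)-1,2-dioxan-3-yl]propanal, anomeric mixture at the silyloxy carbon | C[C@H](C=O)C[C@]1(C)C[C@H](C)C(O[Si](CC)(CC)CC)OO1 | intermediate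
10 | (8-bromooctyl)benzene | BrCCCCCCCCc1ccccc1 | starting material
11 | (8-phenyloctyl)triphenylphosphonium bromide | [Br-].c1ccccc1CCCCCCCC[P+](c1ccccc1)(c1ccccc1)c1ccccc1 | intermediate
12 | (8-phenyloctylidene)triphenylphosphorane | c1ccccc1CCCCCCCC=P(c1ccccc1)(c1ccccc1)c1ccccc1 | intermediate
13 | (3R,5S)-3,5-dimethyl-3-[(2S,3Z)-2-methyl-11-phenylundec-3-en-1-yl]-6-(triethylsilyloxy)-1,2-dioxane, anomeric mixture | C[C@H](/C=C\CCCCCCCc1ccccc1)C[C@]1(C)C[C@H](C)C(O[Si](CC)(CC)CC)OO1 | intermediate
14 | 1-(tert-butyldimethylsilyloxy)-1-methoxyethene | C=C(OC)O[Si](C)(C)C(C)(C)C | starting material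
15 | methyl 2-[(3S,4S,6R)-4,6-dimethyl-6-[(2S,3Z)-2-methyl-11-phenylundec-3-en-1-yl]-1,2-dioxan-3-yl]acetate | C[C@H](/C=C\CCCCCCCc1ccccc1)C[C@]1(C)C[C@H](C)[C@H](CC(=O)OC)OO1 | intermediate
16 | methyl 2-[(3S,4S,6R)-4,6-dimethyl-6-[(2R)-2-methyl-11-phenylundecyl]-1,2-dioxan-3-yl]acetate | C[C@H](CCCCCCCCCc1ccccc1)C[C@]1(C)C[C@H](C)[C@H](CC(=O)OC)OO1 | intermediate
17 | 2-[(3S,4S,6R)-4,6-dimethyl-6-[(2R)-2-methyl-11-phenylundecyl]-1,2-dioxan-3-yl]acetic acid | C[C@H](CCCCCCCCCc1ccccc1)C[C@]1(C)C[C@H](C)[C@H](CC(=O)O)OO1 | target

Total steps: 10. Longest linear sequence: 9 (steps 1–5 and 7–10).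

**Steps most likely to fail**

Step 5 (Proposed new method).
- What may go wrong: The silyl acetal may ionise further, and a second silyl peroxide may capture the cation. The silyl triflate may trigger heterolysis of the O–O bond. The energy gap between an axial methyl and an axial branched arm at C6 is small, so discrimination between the two arms may be weak.
- Fallback (known chemistry): it sets out from 8. Catalytic TsOH in MeOH cleaves the silyl peroxide. Under equilibrating conditions the ring closes to the methyl peroxyacetal, and the second formyl group is held as the dimethyl acetal F1. Mild hydrolysis (PPTS, wet acetone) of the more labile acyclic acetal gives the methoxy-dioxane aldehyde F2. Wittig reaction with 12 gives the methoxy-dioxane alkene F3. TiCl4 and 14 at −78 °C come back to the route at 15. The C6 epimer is removed by chromatography at F2 and re-equilibrated in acidic methanol.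

Step 8.
- What may go wrong: The ring C3–OO bond may ionise instead of C3–OSi. A hydride-shift fragmentation of the peroxyacetal may intervene. Facial selectivity may erode through contact of the bulky ketene acetal with the neighbouring C4 methyl.
- Fallback: it sets out from 13. Diimide gives the saturated silyl peroxyacetal F4. Allyltrimethylsilane with SnCl4 at −78 °C, a smaller and well-precedented nucleophile for peroxycarbenium ions, gives the 3-allyl dioxane F5. Ozonolysis with Me2S work-up gives the aldehyde F6. Oxidation with NaClO2/NaH2PO4/2-methyl-2-butene comes back to the route at 17.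

Step 10.
- What may go wrong: Under base, retro-oxa-Michael opening and re-closure may move C3 to the more stable 3,4-trans arrangement. The C2 enolate may also attack the O–O bond.
- Fallback: it avoids any ester and sets out from 13. The known reagent 1,1-bis(trimethylsilyloxy)ethene with catalytic Me3SiOSO2CF3 at −78 °C gives the trimethylsilyl ester F7. This loses silicon on aqueous work-up to give the unsaturated acid F8. Diimide reduction under the conditions of step 9 comes back to the route at 17.

**Further compounds**
F1 | step 5 | (3R,5S)-3-[(2S)-3,3-dimethoxy-2-methylpropyl]-6-methoxy-3,5-dimethyl-1,2-dioxane | C[C@H](C(OC)OC)C[C@]1(C)C[C@H](C)C(OC)OO1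
F2 | step 5 | (S)-3-[(3R,5S)-6-methoxy-3,5-dimethyl-1,2-dioxan-3-yl]-2-methylpropanal | C[C@H](C=O)C[C@]1(C)C[C@H](C)C(OC)OO1
F3 | step 5 | (3R,5S)-6-methoxy-3,5-dimethyl-3-[(2S,3Z)-2-methyl-11-phenylundec-3-en-1-yl]-1,2-dioxane | C[C@H](/C=C\CCCCCCCc1ccccc1)C[C@]1(C)C[C@H](C)C(OC)OO1
F4 | step 8 | (3R,5S)-3,5-dimethyl-3-[(2R)-2-methyl-11-phenylundecyl]-6-(triethylsilyloxy)-1,2-dioxane | C[C@H](CCCCCCCCCc1ccccc1)C[C@]1(C)C[C@H](C)C(O[Si](CC)(CC)CC)OO1
F5 | step 8 | (3S,4S,6R)-3-allyl-4,6-dimethyl-6-[(2R)-2-methyl-11-phenylundecyl]-1,2-dioxane | C[C@H](CCCCCCCCCc1ccccc1)C[C@]1(C)C[C@H](C)[C@H](CC=C)OO1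
F6 | step 8 | 2-[(3S,4S,6R)-4,6-dimethyl-6-[(2R)-2-methyl-11-phenylundecyl]-1,2-dioxan-3-yl]acetaldehyde | C[C@H](CCCCCCCCCc1ccccc1)C[C@]1(C)C[C@H](C)[C@H](CC=O)OO1
F7 | step 10 | trimethylsilyl 2-[(3S,4S,6R)-4,6-dimethyl-6-[(2S,3Z)-2-methyl-11-phenylundec-3-en-1-yl]-1,2-dioxan-3-yl]acetate | C[C@H](/C=C\CCCCCCCc1ccccc1)C[C@]1(C)C[C@H](C)[C@H](CC(=O)O[Si](C)(C)C)OO1
F8 | step 10 | 2-[(3S,4S,6R)-4,6-dimethyl-6-[(2S,3Z)-2-methyl-11-phenylundec-3-en-1-yl]-1,2-dioxan-3-yl]acetic acid | C[C@H](/C=C\CCCCCCCc1ccccc1)C[C@]1(C)C[C@H](C)[C@H](CC(=O)O)OO1
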